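Take the south-west run, the earlier flask, and read from it how product divides between the hands, to carry that division to the new flask.

in all of them: left-handed substrate 0.71 M; right-handed substrate 0.71 M; partner 1.56 M; racemization catalyst 140 mM
- south-west: free catalyst 120 mM; run made earlier
- flask: free catalyst 78 mM; time 40 h

south-west run (percent of the left-handed substrate and right-handed substrate together charged)

| time / h | left-handed product / % | left-handed substrate / % | right-handed product / % |
|---|---|---|---|
| 1.00 | 0 | 48 | 0 |
| 3.00 | 8 | 44 | 2 |
| 6.00 | 12 | 40 | 3 |
| 8.00 | 17 | 36 | 12 |
| 12.0 | 22 | 37 | 12 |

(scatter of a reading: 2 percentage points)

- concentration of left-handed product at 40 h, in M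
- concentration of left-handed substrate at 40 h, in M
- concentration of right-handed product at 40 h, in M
- concentration of partner at 40 h, in M

Define the left share as c(left-handed product) / [c(left-handed product) + c(right-handed product)], the selectivity factor put as a share. Go through what it needs, assuming both products form on the same free catalyst and partner.

The charges of free catalyst and partner then multiply both rates and cancel, so the guess about 78 mM of free catalyst touches the total, not the share.

The substrates enter as a correction: the rate ratio scales with c(left-handed substrate) / c(right-handed substrate). At 8.00 h the south-west run reads 36 % left-handed and, by difference, 35.0 % right-handed, a factor of 1.03. At 12.0 h the same subtraction gives 29.0 % against 37 %, but this is a reading built from readings each good to 2 percentage points. Take the correction as nil.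

The product readings must be known well, so pool them:

left-handed sum = 59.0 %, right-handed sum = 29.0 %

left share = 0.670

A left-handed reading off by 2 points moves this by 0.00749. A right-handed reading moves it by 0.0152, twice as much.

The forecast gives 0.5 M left-handed product, 0.33 M left-handed substrate, 0.25 M right-handed product and 0.81 M partner, holding that “racemization appears to keep pace and selectivity should stay constant”.

The flask gives 0.456 M, 0.376 M, 0.210 M and 0.572 M respectively.

    partner + free catalyst + left-handed substrate → free catalyst + left-handed product (k = 0.00488 L² mol⁻² min⁻¹)
    partner + free catalyst + right-handed substrate → free catalyst + right-handed product (k = 0.00224 L² mol⁻² min⁻¹)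
    left-handed substrate + racemization catalyst ⇌ right-handed substrate + racemization catalyst, rate k3*[racemization catalyst]*[left-handed substrate] forward; the back reaction follows from the equilibrium constant (k = 0.117 L mol⁻¹ min⁻¹)
    partner → decomposed reagent (k = 1.41 × 10⁻⁴ min⁻¹)

At 40.0 h the flask holds 26.5 % left-handed and 26.6 % right-handed substrate, and its products give a left share of 0.685 against the 0.670 read earlier. Now use the share on the neighbour charged with 2.7 M of partner, which holds 15.8 % and 15.9 % of the two substrates. Its loss of left-handed substrate, doubled, 0.971 M, is about the product made, and 0.670 of that is 0.651 M. That neighbour holds 0.662 M of left-handed product.

Readings and results are calculated for an exercise; the scatter is artificial.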